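**Retrosynthetic overview**
- The target is a C2-symmetric sulfide of two identical 12-membered lactones. Cutting both C2–S bonds gives two molecules of one (E)-5-silyloxy-4-oxo-2-en-11-olide plus one sulfur atom, joined by a new catalyst-controlled two-fold sulfa-Michael addition that sets C2 and C2'.
- The enone macrolide comes from its C4 allylic alcohol, whose C3–C4 bond and 12-membered ring are made by an intramolecular Nozaki–Hiyama–Kishi reaction of an (E)-β-iodoacrylate onto an α-silyloxy aldehyde.
- The open-chain precursor is cut at the C11–O ester bond ((E)-3-iodoacrylic acid) and at C7–C8 (acetylide alkylation), giving (R)-pent-4-yn-2-ol (C8–C12, brings C11) and the iodide of (S)-butane-1,2,4-triol acetonide (C4–C7, brings C5).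
- Ring order: the 12-membered lactone is closed once at the monomer stage (step 9), the two identical rings are then linked through sulfur (step 11), and no ring is formed afterwards.

Assumption: the SMILES is read as the homodimeric sulfide with 2S,5S,11R configuration in both halves (natural-product numbering: C1 lactone carbonyl, C2 sulfur-bearing carbon, C4 ketone, C5 carbinol, C11 methyl-bearing carbinol), and the three building blocks are taken as purchasable.

**Step 1**
Reactants: 1 2-[(4S)-2,2-dimethyl-1,3-dioxolan-4-yl]ethan-1-ol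
Product: 2 (4S)-4-(2-iodoethyl)-2,2-dimethyl-1,3-dioxolane
Conditions: I2, PPh3, imidazole, CH2Cl2, 0 °C → rt
Reagents that add atoms: iodine, [I][I]
Why: Appel-type iodination replaces the primary hydroxyl by SN2 at the CH2 carbon, so the dioxolane stereocentre (future C5) is untouched.

**Step 2**
Reactants: 3 (2R)-pent-4-yn-2-ol; 2 (4S)-4-(2-iodoethyl)-2,2-dimethyl-1,3-dioxolane
Product: 5 (2R)-7-[(4S)-2,2-dimethyl-1,3-dioxolan-4-yl]hept-4-yn-2-ol, via dilithio dianion 4 (not isolated)
Conditions: n-BuLi (2.1 equiv), THF, −78 → −20 °C; then 2, DMPU, −20 °C → rt; then H2O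
Reagents that add atoms: none
Why: Acetylide alkylation (SN2) forms the C7–C8 bond because the acetylide carbon of the dianion is far more nucleophilic toward a primary iodide than the lithium alkoxide; both stereocentres come unchanged from the chiral pool.

**Step 3**
Reactants: 5 (2R)-7-[(4S)-2,2-dimethyl-1,3-dioxolan-4-yl]hept-4-yn-2-ol
Product: 6 (2R)-7-[(4S)-2,2-dimethyl-1,3-dioxolan-4-yl]heptan-2-ol
Conditions: H2 (1 atm), Pd/C (10% palladium on carbon), EtOAc, rt
Reagents that add atoms: none
Why: Catalytic hydrogenation saturates the alkyne to the C6–C10 pentamethylene chain without touching the acetonide or the carbinol.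

**Step 4**
Reactants: 6 (2R)-7-[(4S)-2,2-dimethyl-1,3-dioxolan-4-yl]heptan-2-ol; 7 (2E)-3-iodoprop-2-enoic acid
Product: 8 (2R)-7-[(4S)-2,2-dimethyl-1,3-dioxolan-4-yl]heptan-2-yl (2E)-3-iodoprop-2-enoate
Conditions: DIC, DMAP (10 mol%), CH2Cl2, 0 °C → rt
Reagents that add atoms: none
Why: Steglich esterification acylates the C11 hydroxyl with retention (the C–O bond is not broken), and the E-iodoacrylate is the thermodynamic isomer so its geometry holds.

**Step 5**
Reactants: 8 (2R)-7-[(4S)-2,2-dimethyl-1,3-dioxolan-4-yl]heptan-2-yl (2E)-3-iodoprop-2-enoate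
Product: 9 (2R,8S)-8,9-dihydroxynonan-2-yl (2E)-3-iodoprop-2-enoate
Conditions: AcOH/H2O (4:1), 40 °C
Reagents that add atoms: none
Why: Mild acid hydrolysis of the acetonide frees the C4/C5 diol while the ester and vinyl iodide are stable to aqueous acetic acid.

**Step 6**
Reactants: 9 (2R,8S)-8,9-dihydroxynonan-2-yl (2E)-3-iodoprop-2-enoate
Product: 10 (2R,8S)-8,9-bis[(tert-butyldimethylsilyl)oxy]nonan-2-yl (2E)-3-iodoprop-2-enoate
Conditions: TBSOTf (2.4 equiv), 2,6-lutidine, CH2Cl2, −78 → 0 °C
Reagents that add atoms: tert-butyldimethylsilyl trifluoromethanesulfonate, CC(C)(C)[Si](C)(C)OS(=O)(=O)C(F)(F)F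
Why: Exhaustive silylation with a silyl triflate and a hindered, non-nucleophilic base protects both hydroxyls without adding to the β-iodoacrylate.

**Step 7**
Reactants: 10 (2R,8S)-8,9-bis[(tert-butyldimethylsilyl)oxy]nonan-2-yl (2E)-3-iodoprop-2-enoate
Product: 11 (2R,8S)-8-[(tert-butyldimethylsilyl)oxy]-9-hydroxynonan-2-yl (2E)-3-iodoprop-2-enoate
Conditions: CSA (10 mol%), MeOH/CH2Cl2 (1:1), −10 → 0 °C
Reagents that add atoms: none
Why: Acid-catalysed methanolysis cleaves the less hindered primary silyl ether much faster than the secondary one (selective desilylation).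

**Step 8**
Reactants: 11 (2R,8S)-8-[(tert-butyldimethylsilyl)oxy]-9-hydroxynonan-2-yl (2E)-3-iodoprop-2-enoate
Product: 12 (2R,8S)-8-[(tert-butyldimethylsilyl)oxy]-9-oxononan-2-yl (2E)-3-iodoprop-2-enoate
Conditions: Dess–Martin periodinane, CH2Cl2, 0 °C → rt
Reagents that add atoms: none
Why: Dess–Martin oxidation gives the α-silyloxy aldehyde under non-basic conditions, so the C5 stereocentre does not epimerise; the aldehyde is used at once.

**Step 9**
Reactants: 12 (2R,8S)-8-[(tert-butyldimethylsilyl)oxy]-9-oxononan-2-yl (2E)-3-iodoprop-2-enoate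
Product: 14 (3E,6S,12R)-6-[(tert-butyldimethylsilyl)oxy]-5-hydroxy-12-methyl-1-oxacyclododec-3-en-2-one (both C5 carbinol epimers), via alkenylchromium dichloride 13 (not isolated)
Conditions: CrCl2 (8 equiv), NiCl2 (2 mol%), degassed DMSO, slow addition of 12 to 2 mM, rt; then H2O
Reagents that add atoms: none
Why: Intramolecular Nozaki–Hiyama–Kishi reaction: zerovalent nickel formed from NiCl2 and CrCl2 inserts into the C–I bond and transmetalates to trivalent chromium, and the resulting alkenylchromium adds chemoselectively to the aldehyde under high dilution. This forms the C3–C4 bond and the 12-membered ring with the E geometry retained; the new carbinol configuration is irrelevant because it is oxidised next.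

**Step 10**
Reactants: 14 (3E,6S,12R)-6-[(tert-butyldimethylsilyl)oxy]-5-hydroxy-12-methyl-1-oxacyclododec-3-en-2-one
Product: 15 (3E,6S,12R)-6-[(tert-butyldimethylsilyl)oxy]-12-methyl-1-oxacyclododec-3-ene-2,5-dione
Conditions: Dess–Martin periodinane, CH2Cl2, 0 °C → rt
Reagents that add atoms: none
Why: Dess–Martin oxidation of the allylic alcohol converges both carbinol epimers to the single E-configured 4-oxo-2-enoate macrolide without base that could epimerise C5.

**Step 11**
Reactants: 15 (3E,6S,12R)-6-[(tert-butyldimethylsilyl)oxy]-12-methyl-1-oxacyclododec-3-ene-2,5-dione (two molecules)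
Product: 17 bis{(3S,6S,12R)-6-[(tert-butyldimethylsilyl)oxy]-12-methyl-2,5-dioxo-1-oxacyclododecan-3-yl} sulfide, via monoadduct thiol 16 (not isolated)
Conditions: (Me3Si)2S (0.50 equiv), H2O (0.50 equiv), 9-epi-aminoquinine- or 9-epi-aminoquinidine-derived N-[3,5-bis(trifluoromethyl)phenyl]squaramide (10 mol%, the pseudoenantiomer being chosen to set both sulfur-bearing centres of the product as S), CH2Cl2, sealed vessel under argon, −40 → −20 °C
Reagents that add atoms: hexamethyldisilathiane, C[Si](C)(C)S[Si](C)(C)C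
Why: Proposed new method: water slowly releases H2S from the disilathiane, the quinuclidine nitrogen deprotonates H2S and then the more acidic α-mercapto ester thiol 16, and the squaramide N–H pair binds the C4 ketone, so that hydrosulfide and then thiolate are delivered to C2 (β to the more activating ketone, α to the lactone carbonyl) on its Si face twice in succession; this forms both C2–S bonds and sets both sulfur-bearing centres as S under catalyst control chosen to reinforce peripheral attack on the macrocycle. The closest known reaction type is the bifunctional amine–squaramide-catalysed enantioselective sulfa-Michael addition of thiols or thioacetic acid to enones, which has not been run with a sulfide dianion equivalent as a two-fold linchpin nor on a macrocyclic 4-oxo-2-enoate.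

**Step 12**
Reactants: 17 bis{(3S,6S,12R)-6-[(tert-butyldimethylsilyl)oxy]-12-methyl-2,5-dioxo-1-oxacyclododecan-3-yl} sulfide
Product: 18 Thiocladospolide F, bis[(3S,6S,12R)-6-hydroxy-12-methyl-2,5-dioxo-1-oxacyclododecan-3-yl] sulfide
Conditions: HF·pyridine, THF, 0 °C → rt
Reagents that add atoms: none
Why: Fluoride-mediated desilylation in an acidic medium frees both C5 hydroxyls while avoiding the base that would trigger retro-sulfa-Michael cleavage, C2 epimerisation or α-ketol shift.

**Compound list**
1 | 2-[(4S)-2,2-dimethyl-1,3-dioxolan-4-yl]ethan-1-ol | OCC[C@H]1COC(C)(C)O1 | starting material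
2 | (4S)-4-(2-iodoethyl)-2,2-dimethyl-1,3-dioxolane | ICC[C@H]1COC(C)(C)O1 | intermediate
3 | (2R)-pent-4-yn-2-ol | C[C@@H](O)CC#C | starting material
4 | dilithio dianion of 3, lithium alkoxide and lithium acetylide (not isolated) | C[C@@H]([O-])CC#[C-].[Li+].[Li+] | intermediate
5 | (2R)-7-[(4S)-2,2-dimethyl-1,3-dioxolan-4-yl]hept-4-yn-2-ol | C[C@@H](O)CC#CCC[C@H]1COC(C)(C)O1 | intermediate
6 | (2R)-7-[(4S)-2,2-dimethyl-1,3-dioxolan-4-yl]heptan-2-ol | C[C@@H](O)CCCCC[C@H]1COC(C)(C)O1 | intermediate
7 | (2E)-3-iodoprop-2-enoic acid | OC(=O)/C=C/I | starting material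
8 | (2R)-7-[(4S)-2,2-dimethyl-1,3-dioxolan-4-yl]heptan-2-yl (2E)-3-iodoprop-2-enoate | C[C@@H](OC(=O)/C=C/I)CCCCC[C@H]1COC(C)(C)O1 | intermediate
9 | (2R,8S)-8,9-dihydroxynonan-2-yl (2E)-3-iodoprop-2-enoate | C[C@@H](OC(=O)/C=C/I)CCCCC[C@H](O)CO | intermediate
10 | (2R,8S)-8,9-bis[(tert-butyldimethylsilyl)oxy]nonan-2-yl (2E)-3-iodoprop-2-enoate | C[C@@H](OC(=O)/C=C/I)CCCCC[C@H](O[Si](C)(C)C(C)(C)C)CO[Si](C)(C)C(C)(C)C | intermediate
11 | (2R,8S)-8-[(tert-butyldimethylsilyl)oxy]-9-hydroxynonan-2-yl (2E)-3-iodoprop-2-enoate | C[C@@H](OC(=O)/C=C/I)CCCCC[C@H](O[Si](C)(C)C(C)(C)C)CO | intermediate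
12 | (2R,8S)-8-[(tert-butyldimethylsilyl)oxy]-9-oxononan-2-yl (2E)-3-iodoprop-2-enoate | C[C@@H](OC(=O)/C=C/I)CCCCC[C@H](O[Si](C)(C)C(C)(C)C)C=O | intermediate
13 | alkenylchromium dichloride from 12, trivalent chromium on C3 (not isolated) | C[C@@H](OC(=O)/C=C/[Cr](Cl)Cl)CCCCC[C@H](O[Si](C)(C)C(C)(C)C)C=O | intermediate
14 | (3E,6S,12R)-6-[(tert-butyldimethylsilyl)oxy]-5-hydroxy-12-methyl-1-oxacyclododec-3-en-2-one (C5 epimer mixture) | C[C@@H]1CCCCC[C@H](O[Si](C)(C)C(C)(C)C)C(O)/C=C/C(=O)O1 | intermediate
15 | (3E,6S,12R)-6-[(tert-butyldimethylsilyl)oxy]-12-methyl-1-oxacyclododec-3-ene-2,5-dione | C[C@@H]1CCCCC[C@H](O[Si](C)(C)C(C)(C)C)C(=O)/C=C/C(=O)O1 | intermediate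
16 | (3S,6S,12R)-6-[(tert-butyldimethylsilyl)oxy]-12-methyl-3-sulfanyl-1-oxacyclododecane-2,5-dione (not isolated) | C[C@@H]1CCCCC[C@H](O[Si](C)(C)C(C)(C)C)C(=O)C[C@H](S)C(=O)O1 | intermediate
17 | bis{(3S,6S,12R)-6-[(tert-butyldimethylsilyl)oxy]-12-methyl-2,5-dioxo-1-oxacyclododecan-3-yl} sulfide | C[C@@H]1CCCCC[C@H](O[Si](C)(C)C(C)(C)C)C(=O)C[C@H](S[C@H]2CC(=O)[C@@H](O[Si](C)(C)C(C)(C)C)CCCCC[C@@H](C)OC2=O)C(=O)O1 | intermediate
18 | Thiocladospolide F, bis[(3S,6S,12R)-6-hydroxy-12-methyl-2,5-dioxo-1-oxacyclododecan-3-yl] sulfide | C[C@@H]1CCCCC[C@H](O)C(=O)C[C@H](S[C@H]2CC(=O)[C@@H](O)CCCCC[C@@H](C)OC2=O)C(=O)O1 | target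

**Step count and risks**
Total step count: 12. Longest linear sequence: 12 steps (1 → 18); 3 and 7 enter as purchased building blocks.

Most likely to fail:

1. Step 11 (proposed new two-fold sulfa-Michael linchpin). The risks are poor facial selectivity at C2, stalling at thiol 16, and retro-Michael scrambling. The fallback uses known chemistry and is stepwise and substrate-controlled. It sets out from 15: thioacetic acid with catalytic Et3N in CH2Cl2 at −40 °C adds conjugately at C2 to give thioacetate F7, whose 2S epimer is separated by chromatography. Mild S-deacetylation with cysteamine (degassed MeOH/pH 8 buffer, rt) gives thiol 16, here isolated. Amine-catalysed sulfa-Michael addition of 16 to a second equivalent of 15 (Et3N 10 mol%, CH2Cl2, −20 °C), with chromatographic removal of the minor 2'-epimer, comes back to the route at 17.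

2. Step 9 (NHK macrocyclisation). The risks are oligomerisation and reduction of the iodoacrylate. The fallback closes the ring at C2=C3 by ring-closing metathesis and sets out from 6. Acryloyl chloride/Et3N gives acrylate F1. Aqueous AcOH gives diol F2. TBSOTf/2,6-lutidine gives bis-silyl ether F3. CSA/MeOH gives primary alcohol F4. Dess–Martin oxidation gives aldehyde F5. Vinylmagnesium bromide (CH2=CHMgBr, THF, −78 °C, aldehyde-selective) gives allylic alcohol F6 as a carbinol epimer mixture. Ring-closing metathesis with second-generation Grubbs catalyst, RuCl2(=CHPh)(H2IMes)(PCy3), in refluxing CH2Cl2 at 1 mM, with chromatographic removal of any Z isomer, comes back to the route at 14.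

3. Step 12 (final double desilylation on the base-sensitive β-keto sulfide). The risks are incomplete cleavage of the hindered α-keto silyl ethers and retro-Michael loss of sulfur. The fallback removes the protecting group before sulfur is introduced and sets out from 15. Aqueous HF in MeCN at 0 °C gives hydroxy enone F8. F8 is then submitted to the step 11 conditions (or to the thioacetate sequence above), passing through hydroxy thiol F9 (not isolated), and comes back to the route directly at 18.

**Further compounds**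
F1 | step 9 | (2R)-7-[(4S)-2,2-dimethyl-1,3-dioxolan-4-yl]heptan-2-yl prop-2-enoate | C[C@@H](OC(=O)C=C)CCCCC[C@H]1COC(C)(C)O1
F2 | step 9 | (2R,8S)-8,9-dihydroxynonan-2-yl prop-2-enoate | C[C@@H](OC(=O)C=C)CCCCC[C@H](O)CO
F3 | step 9 | (2R,8S)-8,9-bis[(tert-butyldimethylsilyl)oxy]nonan-2-yl prop-2-enoate | C[C@@H](OC(=O)C=C)CCCCC[C@H](O[Si](C)(C)C(C)(C)C)CO[Si](C)(C)C(C)(C)C
F4 | step 9 | (2R,8S)-8-[(tert-butyldimethylsilyl)oxy]-9-hydroxynonan-2-yl prop-2-enoate | C[C@@H](OC(=O)C=C)CCCCC[C@H](O[Si](C)(C)C(C)(C)C)CO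
F5 | step 9 | (2R,8S)-8-[(tert-butyldimethylsilyl)oxy]-9-oxononan-2-yl prop-2-enoate | C[C@@H](OC(=O)C=C)CCCCC[C@H](O[Si](C)(C)C(C)(C)C)C=O
F6 | step 9 | (2R,8S)-8-[(tert-butyldimethylsilyl)oxy]-9-hydroxyundec-10-en-2-yl prop-2-enoate (C9 epimer mixture) | C[C@@H](OC(=O)C=C)CCCCC[C@H](O[Si](C)(C)C(C)(C)C)C(O)C=C
F7 | step 11 | (3S,6S,12R)-3-(acetylsulfanyl)-6-[(tert-butyldimethylsilyl)oxy]-12-methyl-1-oxacyclododecane-2,5-dione | C[C@@H]1CCCCC[C@H](O[Si](C)(C)C(C)(C)C)C(=O)C[C@H](SC(C)=O)C(=O)O1
F8 | step 12 | (3E,6S,12R)-6-hydroxy-12-methyl-1-oxacyclododec-3-ene-2,5-dione | C[C@@H]1CCCCC[C@H](O)C(=O)/C=C/C(=O)O1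
F9 | step 12 | (3S,6S,12R)-6-hydroxy-12-methyl-3-sulfanyl-1-oxacyclododecane-2,5-dione | C[C@@H]1CCCCC[C@H](O)C(=O)C[C@H](S)C(=O)O1
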